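The flask is read through a value of 0.316, the pool constant K_p: the first step's constant times the second's, divided by one plus the dormant step's, which at rest equals [target][released group] / ([pool][reagent]), the pool being starting material plus dormant form.

    starting material + reagent ⇌ intermediate (K1 = 5.4 /M, k1 = 4.4 /M/min)
    intermediate ⇌ target + released group (K2 = 0.11 M, k2 = 0.17 /min)
    solid substrate ⇌ starting material, rate k3*(cs3 - [starting material]) while solid is left; crystals form when [starting material] > cs3 (cs3 = 49 mM, k3 = 0.29 /min)
    starting material ⇌ dormant form (K4 = 0.88, k4 = 0.028 /min)

solid substrate 0.050 M; reagent 0.0350 M; time 20 h

1. at 20 h, what has stopped the reaction, if anything has (for what has run out or reacted, a solid counts together with what of it has only dissolved) (the reagent has run out first / it is still moving / all of the solid substrate has reacted / forward and back rates have come level)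
2. part of the solid substrate that has turned into other species by 20 h (what has only dissolved does not count)
3. how much target there is at 20 h, in percent of the solid substrate charged

- as a solid, counted per litre of solution: solid substrate
- at the start none of the solid substrate is in solution
- what has only dissolved of solid substrate counts as not reacted
- the reaction counts as stopped when no species that holds the solid substrate changes by six tenths of a point or more over the second half of the time
- what has gone from starting material into another species counts as reacted, even if it can come back
- run time (flask): 20 h

The question can be turned round: what would this flask need for the reagent, the limiting reagent by charge, to run out first? The forward half-lives of the reacting steps, at most 0.41 h, are far shorter than the 20 h of the run, so the reckoning here takes the balance as reached within the run and works with K_p. Let x be the target formed, and freeze the intermediate at zero, since its ratio to starting material, taken at the charged reagent, is 0.19. Then pool and reagent each fall by x, and K_p = x·x / ((c_s − x)(c_r − x)), where c_s and c_r are the charges of solid substrate and reagent. With 0.350 mM of reagent left, this ratio would read 223, which is 706 times K_p, so the reckoning here commits to level rates. It gives x = 14.9 mM, or 29.8% target. In this reckoning starting material then stands at 18.7 mM, below the solubility of 49 mM, so the reckoning keeps no solid.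

The forecast says forward and back rates have come level, with conversion 63.9% (62.5% to 65.5%) and target 28.5% (27.5% to 29.5%), holding that “every step relaxes within about an hour or two”. The target reckoned here lies 1.3 percentage points above it.

The simulation gives forward and back rates have come level, conversion 63.9% and target 28.5%. In this flask, the first and dormant steps ran while the solid was dissolving, with starting material made 4.11 times faster than it was used at 0.0393 h, and from 2.00 h to 200 h the states stand still, with 54.1% of the reagent left. Filled with the states of this flask at 20.0 h, the ratio of K_p reads 0.316, while intermediate stands at 3.69%, where the reckoning here had frozen it at zero. A neighbour flask charged with 0.013 M of solid substrate is reckoned from the same K_p at 55.1% target, and that flask holds 53.7%.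

(The numbers of this flask were chosen freely; no experiment stands behind them.)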